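**Retrosynthetic overview** (halimane numbering: ring A = C1–C5 and C10, ring B = C5–C10, side chain C11–C16, C17 on C8, C20 on C9, carboxyl on C4)
1. Target ⇐ acetylation and fluoride deprotection ⇐ B-alkyl Suzuki–Miyaura coupling (C12–C13) of a C9-vinyl octalin with an (E)-alkenyl iodide (C13–C16).
2. Ring B ⇐ 6-exo Mizoroki–Heck cyclisation that forms C9–C10 from a ring A vinyl bromide (C10) and a side-chain (E)-alkene C9=C11. The enabling feature is the quaternary C9 of ring B: it lies between sp2 C10 (C1=C10 of ring A) and the two-carbon arm C11–C12 and carries no hydrogen, which is the vinyl–C(quaternary)–CH=CH2 pattern a Heck reaction leaves behind.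
3. Heck precursor ⇐ phosphine-directed syn SN2′ coupling (C5–C6) of a chain Grignard reagent with a 2-bromocyclohexenyl benzoate; this sets C5 and moves the ring alkene to C1=C10 with bromine on C10.
4. Chain ⇐ Johnson–Claisen rearrangement with chirality transfer (C8); ring A carbinol ⇐ CBS reduction; ring A itself ⇐ catalytic asymmetric Diels–Alder reaction (C4).
5. Order of ring formation: ring A first (Diels–Alder), ring B second (key step).

Key step: step 12

Assumption: the catalyst antipodes named (CBS oxazaborolidines) are those expected from the accepted models to give the configurations drawn; the mirror-image catalyst would be taken if the sense proved opposite.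

**Route**

Step 1
Reactants: 1 (E)-1-(dimethylamino)-3-(tert-butyldimethylsilyloxy)buta-1,3-diene; 2 methacrolein
Product: 4 (S)-1-methyl-4-oxocyclohex-2-ene-1-carbaldehyde, via cycloadduct 3 (not isolated)
Conditions: (salen)CrSbF6 (5 mol %, its enantiomer chosen to give (S)-4; salen = N,N'-bis(3,5-di-tert-butylsalicylidene)-trans-cyclohexane-1,2-diamine dianion, trivalent chromium), 4 Å MS, CH2Cl2, −40 °C; then 1 M HCl, THF, 0 °C
Reagents that add atoms: none
Why: Catalytic asymmetric Diels–Alder reaction of a 1-amino-3-siloxy diene with an α-substituted acrolein, in which the chromium–salen Lewis acid binds the aldehyde and shields one face so that the quaternary C4 is set, and the acid then hydrolyses the silyl enol ether and expels dimethylamine by β-elimination to give the enone.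

Step 2
Reactants: 4 (S)-1-methyl-4-oxocyclohex-2-ene-1-carbaldehyde
Product: 5 (S)-1-methyl-4-oxocyclohex-2-ene-1-carboxylic acid
Conditions: NaClO2, NaH2PO4, 2-methyl-2-butene, t-BuOH/H2O, 0 °C → rt
Reagents that add atoms: sodium chlorite [Na+].[O-]Cl=O
Why: Pinnick oxidation should convert the aldehyde into the acid without touching the enone, and the quaternary centre cannot epimerise.

Step 3
Reactants: 5 (S)-1-methyl-4-oxocyclohex-2-ene-1-carboxylic acid
Product: 6 2-(trimethylsilyl)ethyl (S)-1-methyl-4-oxocyclohex-2-ene-1-carboxylate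
Conditions: 2-(trimethylsilyl)ethanol, DCC, DMAP (cat.), CH2Cl2, 0 °C → rt
Reagents that add atoms: 2-(trimethylsilyl)ethanol C[Si](C)(C)CCO
Why: Steglich esterification; this ester is chosen because fluoride later removes it by fragmentation at silicon, independent of the steric shielding of the carbonyl group.

Step 4
Reactants: 6 2-(trimethylsilyl)ethyl (S)-1-methyl-4-oxocyclohex-2-ene-1-carboxylate
Product: 8 2-(trimethylsilyl)ethyl (S)-3-bromo-1-methyl-4-oxocyclohex-2-ene-1-carboxylate, via trans-dibromide 7 (not isolated)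
Conditions: Br2, CH2Cl2, 0 °C; then Et3N, 0 °C → rt
Reagents that add atoms: bromine BrBr
Why: Bromination–dehydrobromination of the enone (addition of bromine, then E1cB loss of HBr) should place the halogen on the α-carbon, the future C10.

Step 5
Reactants: 8 2-(trimethylsilyl)ethyl (S)-3-bromo-1-methyl-4-oxocyclohex-2-ene-1-carboxylate
Product: 9 2-(trimethylsilyl)ethyl (1S,4S)-3-bromo-4-hydroxy-1-methylcyclohex-2-ene-1-carboxylate
Conditions: (R)-2-methyl-CBS-oxazaborolidine (20 mol %), BH3·THF, THF, −20 °C; MeOH, then aqueous work-up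
Reagents that add atoms: none
Why: Corey–Bakshi–Shibata reduction in which the bromoalkenyl arm acts as the large ketone substituent, so the catalyst rather than the remote C4 centre should fix the carbinol centre (C1) with the hydroxyl cis to the C4 methyl.

Step 6
Reactants: 9 2-(trimethylsilyl)ethyl (1S,4S)-3-bromo-4-hydroxy-1-methylcyclohex-2-ene-1-carboxylate
Product: 10 (1S,4S)-2-bromo-4-methyl-4-{[2-(trimethylsilyl)ethoxy]carbonyl}cyclohex-2-en-1-yl 2-(diphenylphosphanyl)benzoate
Conditions: 2-(diphenylphosphanyl)benzoic acid, DCC, DMAP (cat.), CH2Cl2, rt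
Reagents that add atoms: 2-(diphenylphosphanyl)benzoic acid OC(=O)c1ccccc1P(c1ccccc1)c1ccccc1
Why: Steglich esterification installs the o-DPPB leaving group, whose phosphine will hold the copper reagent on the face of the C1–O bond in step 11.

Step 7
Reactants: 11 (E)-3-methylpent-3-en-2-one
Product: 12 (2R,3E)-3-methylpent-3-en-2-ol
Conditions: (S)-2-methyl-CBS-oxazaborolidine (10 mol %), catecholborane, toluene, −78 °C; aq. NaOH work-up
Reagents that add atoms: none
Why: Corey–Bakshi–Shibata reduction of the enone (alkenyl group as the large substituent) should set the carbinol centre that is relayed to C8 in step 8.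

Step 8
Reactants: 12 (2R,3E)-3-methylpent-3-en-2-ol
Product: 13 ethyl (3R,4E)-3,4-dimethylhex-4-enoate
Conditions: CH3C(OEt)3, EtCO2H (cat.), 140 °C, ethanol distilled off
Reagents that add atoms: triethyl orthoacetate CCOC(C)(OCC)OCC
Why: Johnson–Claisen rearrangement through a chair transition state with the carbinol methyl equatorial: the C7–C8 bond forms on the face from which oxygen leaves, so the carbinol configuration is transferred to C8 and the new trisubstituted alkene (C9=C11) should be E.

Step 9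
Reactants: 13 ethyl (3R,4E)-3,4-dimethylhex-4-enoate
Product: 14 (3R,4E)-3,4-dimethylhex-4-en-1-ol
Conditions: LiAlH4, Et2O, 0 °C; aq. NaOH work-up
Reagents that add atoms: none
Why: Hydride reduction of the ester to the primary alcohol leaves the stereocentre and the alkene untouched.

Step 10
Reactants: 14 (3R,4E)-3,4-dimethylhex-4-en-1-ol
Product: 15 (2E,4R)-6-bromo-3,4-dimethylhex-2-ene
Conditions: CBr4, PPh3, CH2Cl2, 0 °C
Reagents that add atoms: carbon tetrabromide BrC(Br)(Br)Br
Why: Appel bromination of the primary alcohol (SN2 at a CH2 group, no stereocentre involved).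

Step 11
Reactants: 15 (2E,4R)-6-bromo-3,4-dimethylhex-2-ene; 10 (1S,4S)-2-bromo-4-methyl-4-{[2-(trimethylsilyl)ethoxy]carbonyl}cyclohex-2-en-1-yl 2-(diphenylphosphanyl)benzoate
Product: 17 2-(trimethylsilyl)ethyl (1S,2R)-3-bromo-2-[(3R,4E)-3,4-dimethylhex-4-en-1-yl]-1-methylcyclohex-3-ene-1-carboxylate, via Grignard reagent 16 (not isolated)
Conditions: 15, Mg, Et2O, reflux; then slow addition to 10, CuBr·SMe2 (50 mol %), Et2O, rt; aq. NH4Cl
Reagents that add atoms: none
Why: Copper-mediated allylic substitution (SN2′) of a Grignard reagent directed by the phosphine of the o-DPPB leaving group: the alkyl group should be delivered to C5 on the face from which the benzoate departs (syn, anti to the pseudoaxial ester on C4), which sets C5 with the chain cis to the C4 methyl, while the double bond moves to C1=C10 and the bromine stays on C10.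

Step 12
Reactants: 17 2-(trimethylsilyl)ethyl (1S,2R)-3-bromo-2-[(3R,4E)-3,4-dimethylhex-4-en-1-yl]-1-methylcyclohex-3-ene-1-carboxylate
Product: 18 2-(trimethylsilyl)ethyl (1S,5S,6R,8aS)-5-ethenyl-1,5,6-trimethyl-1,2,3,5,6,7,8,8a-octahydronaphthalene-1-carboxylate
Conditions: Pd(OAc)2 (10 mol %), PPh3 (30 mol %), K2CO3, MeCN (degassed), 80 °C
Reagents that add atoms: none
Why: Zerovalent palladium inserts into the C10–Br bond, the vinylpalladium bromide adds syn across the tethered C9=C11 alkene (new C9–C10 bond, palladium on C11), and β-hydride elimination, possible only towards C12 because C9 is now quaternary, releases the C9 vinyl group while C1=C10 stays in place. The closest known reaction type is the intramolecular Mizoroki–Heck cyclisation of vinyl halides onto trisubstituted alkenes that builds all-carbon quaternary centres in six-membered rings. Ring B closes in the 6-exo-trig mode, C10 adding to the fully substituted alkene carbon C9 (7-endo attack at C11 would put palladium on a tertiary carbon and is disfavoured). The one new stereocentre, C9, is controlled by C5: insertion needs the C10–Pd and C9=C11 bonds eclipsed, ring A holds C4 near the plane of the C1=C10 bond, and so the only chair-like tether has H5 and the C9=C11 bond axial on the same face, which puts C11 cis to H5 and the C9 methyl equatorial, cis to the pre-set (axial) C8 methyl. The step needs exo regioselectivity, this facial selectivity and a single direction of β-hydride elimination; the tether length, the ring-fusion constraint of ring A and the absence of hydrogen on C9 should secure them, and the terminal vinyl group cannot migrate into conjugation.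

Step 13
Reactants: 19 but-2-yn-1-ol
Product: 20 tert-butyl(but-2-yn-1-yloxy)dimethylsilane
Conditions: TBSCl, imidazole, DMF, rt
Reagents that add atoms: tert-butyldimethylsilyl chloride CC(C)(C)[Si](C)(C)Cl
Why: Silylation of the primary propargylic alcohol.

Step 14
Reactants: 20 tert-butyl(but-2-yn-1-yloxy)dimethylsilane
Product: 22 (E)-tert-butyl[(3-iodobut-2-en-1-yl)oxy]dimethylsilane, via alkenylzirconocene chloride 21 (not isolated)
Conditions: Cp2Zr(H)Cl (1.5 equiv), THF, rt → 50 °C; then I2, 0 °C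
Reagents that add atoms: iodine II
Why: Hydrozirconation–iodination: syn addition of Zr–H, with zirconium ending after equilibration with excess reagent on the less hindered, methyl-bearing alkyne carbon, and iodinolysis with retention should give the E-alkenyl iodide.

Step 15
Reactants: 18 2-(trimethylsilyl)ethyl (1S,5S,6R,8aS)-5-ethenyl-1,5,6-trimethyl-1,2,3,5,6,7,8,8a-octahydronaphthalene-1-carboxylate; 22 (E)-tert-butyl[(3-iodobut-2-en-1-yl)oxy]dimethylsilane
Product: 24 2-(trimethylsilyl)ethyl (1S,5S,6R,8aS)-5-[(3E)-5-(tert-butyldimethylsilyloxy)-3-methylpent-3-en-1-yl]-1,5,6-trimethyl-1,2,3,5,6,7,8,8a-octahydronaphthalene-1-carboxylate, via B-alkyl borane 23 (not isolated)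
Conditions: 9-BBN, THF, rt → 50 °C; then 22, PdCl2(dppf) (10 mol %), AsPh3, Cs2CO3, DMF/H2O, rt
Reagents that add atoms: none
Why: B-alkyl Suzuki–Miyaura coupling: 9-BBN should hydroborate only the monosubstituted vinyl group at its terminus (the trisubstituted C1=C10 alkene is inert), and the sp3–sp2 coupling retains the E geometry of the iodide.

Step 16
Reactants: 24 2-(trimethylsilyl)ethyl (1S,5S,6R,8aS)-5-[(3E)-5-(tert-butyldimethylsilyloxy)-3-methylpent-3-en-1-yl]-1,5,6-trimethyl-1,2,3,5,6,7,8,8a-octahydronaphthalene-1-carboxylate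
Product: 25 (1S,5S,6R,8aS)-5-[(3E)-5-hydroxy-3-methylpent-3-en-1-yl]-1,5,6-trimethyl-1,2,3,5,6,7,8,8a-octahydronaphthalene-1-carboxylic acid
Conditions: Bu4NF, THF, rt → 50 °C; then dilute HCl to pH 3
Reagents that add atoms: none
Why: Fluoride cleaves the silyl ether and fragments the 2-(trimethylsilyl)ethyl ester (attack at silicon, loss of ethene), so the hindered carboxyl group should be freed without hydroxide.

Step 17
Reactants: 25 (1S,5S,6R,8aS)-5-[(3E)-5-hydroxy-3-methylpent-3-en-1-yl]-1,5,6-trimethyl-1,2,3,5,6,7,8,8a-octahydronaphthalene-1-carboxylic acid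
Product: 26 (1S,5S,6R,8aS)-5-[(3E)-5-acetoxy-3-methylpent-3-en-1-yl]-1,5,6-trimethyl-1,2,3,5,6,7,8,8a-octahydronaphthalene-1-carboxylic acid
Conditions: Ac2O, pyridine, DMAP (cat.), CH2Cl2, rt; then H2O/NaHCO3, acidify
Reagents that add atoms: acetic anhydride CC(=O)OC(C)=O
Why: Acetylation of the primary allylic alcohol; any mixed anhydride formed at the hindered acid is hydrolysed in the aqueous work-up.

**Compound list**

1 | (E)-1-(dimethylamino)-3-(tert-butyldimethylsilyloxy)buta-1,3-diene | CN(C)/C=C/C(=C)O[Si](C)(C)C(C)(C)C | starting material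
2 | methacrolein (2-methylprop-2-enal) | CC(=C)C=O | starting material
3 | (1S,2R)-2-(dimethylamino)-1-methyl-4-(tert-butyldimethylsilyloxy)cyclohex-3-ene-1-carbaldehyde (endo cycloadduct) | CN(C)[C@@H]1C=C(O[Si](C)(C)C(C)(C)C)CC[C@]1(C)C=O | intermediate
4 | (S)-1-methyl-4-oxocyclohex-2-ene-1-carbaldehyde | O=C1C=C[C@@](C)(C=O)CC1 | intermediate
5 | (S)-1-methyl-4-oxocyclohex-2-ene-1-carboxylic acid | O=C1C=C[C@@](C)(C(=O)O)CC1 | intermediate
6 | 2-(trimethylsilyl)ethyl (S)-1-methyl-4-oxocyclohex-2-ene-1-carboxylate | O=C1C=C[C@@](C)(C(=O)OCC[Si](C)(C)C)CC1 | intermediate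
7 | 2-(trimethylsilyl)ethyl (1R,2S,3S)-2,3-dibromo-1-methyl-4-oxocyclohexane-1-carboxylate (trans-dibromide, drawn as the diaxial adduct) | O=C1[C@H](Br)[C@@H](Br)[C@@](C)(C(=O)OCC[Si](C)(C)C)CC1 | intermediate
8 | 2-(trimethylsilyl)ethyl (S)-3-bromo-1-methyl-4-oxocyclohex-2-ene-1-carboxylate | O=C1C(Br)=C[C@@](C)(C(=O)OCC[Si](C)(C)C)CC1 | intermediate
9 | 2-(trimethylsilyl)ethyl (1S,4S)-3-bromo-4-hydroxy-1-methylcyclohex-2-ene-1-carboxylate (hydroxyl cis to the ring methyl) | O[C@@H]1C(Br)=C[C@@](C)(C(=O)OCC[Si](C)(C)C)CC1 | intermediate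
10 | (1S,4S)-2-bromo-4-methyl-4-{[2-(trimethylsilyl)ethoxy]carbonyl}cyclohex-2-en-1-yl 2-(diphenylphosphanyl)benzoate | O=C(O[C@@H]1C(Br)=C[C@@](C)(C(=O)OCC[Si](C)(C)C)CC1)c1ccccc1P(c1ccccc1)c1ccccc1 | intermediate
11 | (E)-3-methylpent-3-en-2-one | CC(=O)/C(C)=C/C | starting material
12 | (2R,3E)-3-methylpent-3-en-2-ol | C[C@@H](O)/C(C)=C/C | intermediate
13 | ethyl (3R,4E)-3,4-dimethylhex-4-enoate | CCOC(=O)C[C@@H](C)/C(C)=C/C | intermediate
14 | (3R,4E)-3,4-dimethylhex-4-en-1-ol | OCC[C@@H](C)/C(C)=C/C | intermediate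
15 | (2E,4R)-6-bromo-3,4-dimethylhex-2-ene | BrCC[C@@H](C)/C(C)=C/C | intermediate
16 | [(3R,4E)-3,4-dimethylhex-4-en-1-yl]magnesium bromide | Br[Mg]CC[C@@H](C)/C(C)=C/C | intermediate
17 | 2-(trimethylsilyl)ethyl (1S,2R)-3-bromo-2-[(3R,4E)-3,4-dimethylhex-4-en-1-yl]-1-methylcyclohex-3-ene-1-carboxylate | BrC1=CCC[C@](C)(C(=O)OCC[Si](C)(C)C)[C@H]1CC[C@@H](C)/C(C)=C/C | intermediate
18 | 2-(trimethylsilyl)ethyl (1S,5S,6R,8aS)-5-ethenyl-1,5,6-trimethyl-1,2,3,5,6,7,8,8a-octahydronaphthalene-1-carboxylate | C=C[C@]1(C)C2=CCC[C@](C)(C(=O)OCC[Si](C)(C)C)[C@H]2CC[C@H]1C | intermediate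
19 | but-2-yn-1-ol | CC#CCO | starting material
20 | tert-butyl(but-2-yn-1-yloxy)dimethylsilane | CC#CCO[Si](C)(C)C(C)(C)C | intermediate
21 | (E)-[4-(tert-butyldimethylsilyloxy)but-2-en-2-yl]chlorobis(cyclopentadienyl)zirconium | C/C(=C\CO[Si](C)(C)C(C)(C)C)[Zr](Cl)(C1C=CC=C1)C1C=CC=C1 | intermediate
22 | (E)-tert-butyl[(3-iodobut-2-en-1-yl)oxy]dimethylsilane | I/C(C)=C/CO[Si](C)(C)C(C)(C)C | intermediate
23 | 2-(trimethylsilyl)ethyl (1S,5S,6R,8aS)-5-[2-(9-borabicyclo[3.3.1]nonan-9-yl)ethyl]-1,5,6-trimethyl-1,2,3,5,6,7,8,8a-octahydronaphthalene-1-carboxylate | C1CCC2CCCC1B2CC[C@]3(C)C4=CCC[C@](C)(C(=O)OCC[Si](C)(C)C)[C@H]4CC[C@H]3C | intermediate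
24 | 2-(trimethylsilyl)ethyl (1S,5S,6R,8aS)-5-[(3E)-5-(tert-butyldimethylsilyloxy)-3-methylpent-3-en-1-yl]-1,5,6-trimethyl-1,2,3,5,6,7,8,8a-octahydronaphthalene-1-carboxylate | CC(C)(C)[Si](C)(C)OC/C=C(\C)CC[C@]1(C)C2=CCC[C@](C)(C(=O)OCC[Si](C)(C)C)[C@H]2CC[C@H]1C | intermediate
25 | (1S,5S,6R,8aS)-5-[(3E)-5-hydroxy-3-methylpent-3-en-1-yl]-1,5,6-trimethyl-1,2,3,5,6,7,8,8a-octahydronaphthalene-1-carboxylic acid | OC/C=C(\C)CC[C@]1(C)C2=CCC[C@](C)(C(=O)O)[C@H]2CC[C@H]1C | intermediate
26 | (1S,5S,6R,8aS)-5-[(3E)-5-acetoxy-3-methylpent-3-en-1-yl]-1,5,6-trimethyl-1,2,3,5,6,7,8,8a-octahydronaphthalene-1-carboxylic acid (CNP0276297.1) | CC(=O)OC/C=C(\C)CC[C@]1(C)C2=CCC[C@](C)(C(=O)O)[C@H]2CC[C@H]1C | target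

**Step count and risks**

Total step count: 17. Longest linear sequence: 11 steps (steps 1–6, 11, 12, 15, 16, 17).

Steps most likely to fail:

1. Step 12 (Heck cyclisation). Carbopalladation at the fully substituted alkene carbon may be slow, so that proto-debromination and palladium-hydride alkene migration compete, or the two faces of the C9=C11 alkene may not be discriminated well enough. The fallback makes the same bond through a palladium enolate instead of an alkene insertion; it sets out from 17 and comes back at 18. The electron-rich side-chain alkene of 17 would be hydroborated chemoselectively (BH3·SMe2, THF, 0 °C; NaBO3) to the secondary alcohol 2-(trimethylsilyl)ethyl (1S,2R)-3-bromo-2-[(3R)-5-hydroxy-3,4-dimethylhexyl]-1-methylcyclohex-3-ene-1-carboxylate F1. Swern oxidation would give the methyl ketone 2-(trimethylsilyl)ethyl (1S,2R)-3-bromo-2-[(3R)-3,4-dimethyl-5-oxohexyl]-1-methylcyclohex-3-ene-1-carboxylate F2. Palladium-catalysed intramolecular α-alkenylation of its enolate with the vinyl bromide (Pd(PPh3)4, KOPh, THF, 65 °C; only the C9 enolate can close a six-membered ring) should give the bicyclic methyl ketone 2-(trimethylsilyl)ethyl (1S,5S,6R,8aS)-5-acetyl-1,5,6-trimethyl-1,2,3,5,6,7,8,8a-octahydronaphthalene-1-carboxylate F3. Its only enolisable side is the methyl group, so KN(SiMe3)2/PhNTf2 would give the enol triflate 2-(trimethylsilyl)ethyl (1S,5S,6R,8aS)-1,5,6-trimethyl-5-[1-(trifluoromethylsulfonyloxy)ethenyl]-1,2,3,5,6,7,8,8a-octahydronaphthalene-1-carboxylate F4, and Pd(OAc)2/PPh3/HCO2H–Bu3N would reduce it to 18.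

2. Step 11 (directed allylic substitution). The organocopper may leak to direct α-substitution or to attack from the face opposite the director, or it may undergo metal–halogen exchange or coupling at the vinyl bromide. The fallback replaces the organometallic coupling by a sigmatropic, suprafacial carbon transfer; it sets out from 9 and 16 and comes back at 17. Quenching 16 with CO2 would give (4R,5E)-4,5-dimethylhept-5-enoic acid F5. Steglich esterification with 9 would give (1S,4S)-2-bromo-4-methyl-4-{[2-(trimethylsilyl)ethoxy]carbonyl}cyclohex-2-en-1-yl (4R,5E)-4,5-dimethylhept-5-enoate F6. Ireland–Claisen rearrangement (LiN(SiMe3)2, TMSCl, THF, −78 °C → reflux) should deliver the α-carbon to C5 on the face of the departing oxygen and move the alkene to C1=C10, giving 2-(trimethylsilyl)ethyl (1S,2R)-3-bromo-2-[(3R,4E)-1-carboxy-3,4-dimethylhex-4-en-1-yl]-1-methylcyclohex-3-ene-1-carboxylate F7. Barton decarboxylation through its N-hydroxypyridine-2-thione ester F8 (DCC; then t-BuSH, visible light) would remove the extra carboxyl group and give 17.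

3. Step 15 (hydroboration and B-alkyl coupling). Hydroboration of the neopentyl-type vinyl group may be slow, and the alkyl borane may be lost by protodeboronation or β-hydride pathways before transmetalation. The fallback isolates the C12 carbon as an iodide and couples it as an organozinc; it sets out from 18 and comes back at 24. Hydroboration with 9-BBN and oxidative work-up (NaOH, H2O2) would give the primary alcohol 2-(trimethylsilyl)ethyl (1S,5S,6R,8aS)-5-(2-hydroxyethyl)-1,5,6-trimethyl-1,2,3,5,6,7,8,8a-octahydronaphthalene-1-carboxylate F9. Appel iodination (I2, PPh3, imidazole) would give the iodide 2-(trimethylsilyl)ethyl (1S,5S,6R,8aS)-5-(2-iodoethyl)-1,5,6-trimethyl-1,2,3,5,6,7,8,8a-octahydronaphthalene-1-carboxylate F10. Zinc insertion (Zn dust, LiCl, THF) would give the alkylzinc iodide F11, and Negishi coupling with 22 (Pd(OAc)2, SPhos, THF) would give 24.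

**Further compounds**

F1 | step 12 | 2-(trimethylsilyl)ethyl (1S,2R)-3-bromo-2-[(3R)-5-hydroxy-3,4-dimethylhexyl]-1-methylcyclohex-3-ene-1-carboxylate (mixture at the two new centres) | BrC1=CCC[C@](C)(C(=O)OCC[Si](C)(C)C)[C@H]1CC[C@@H](C)C(C)C(C)O
F2 | step 12 | 2-(trimethylsilyl)ethyl (1S,2R)-3-bromo-2-[(3R)-3,4-dimethyl-5-oxohexyl]-1-methylcyclohex-3-ene-1-carboxylate (mixture at the carbon next to the ketone) | BrC1=CCC[C@](C)(C(=O)OCC[Si](C)(C)C)[C@H]1CC[C@@H](C)C(C)C(C)=O
F3 | step 12 | 2-(trimethylsilyl)ethyl (1S,5S,6R,8aS)-5-acetyl-1,5,6-trimethyl-1,2,3,5,6,7,8,8a-octahydronaphthalene-1-carboxylate | CC(=O)[C@]1(C)C2=CCC[C@](C)(C(=O)OCC[Si](C)(C)C)[C@H]2CC[C@H]1C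
F4 | step 12 | 2-(trimethylsilyl)ethyl (1S,5S,6R,8aS)-1,5,6-trimethyl-5-[1-(trifluoromethylsulfonyloxy)ethenyl]-1,2,3,5,6,7,8,8a-octahydronaphthalene-1-carboxylate | C=C(OS(=O)(=O)C(F)(F)F)[C@]1(C)C2=CCC[C@](C)(C(=O)OCC[Si](C)(C)C)[C@H]2CC[C@H]1C
F5 | step 11 | (4R,5E)-4,5-dimethylhept-5-enoic acid | OC(=O)CC[C@@H](C)/C(C)=C/C
F6 | step 11 | (1S,4S)-2-bromo-4-methyl-4-{[2-(trimethylsilyl)ethoxy]carbonyl}cyclohex-2-en-1-yl (4R,5E)-4,5-dimethylhept-5-enoate | O=C(CC[C@@H](C)/C(C)=C/C)O[C@@H]1C(Br)=C[C@@](C)(C(=O)OCC[Si](C)(C)C)CC1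
F7 | step 11 | 2-(trimethylsilyl)ethyl (1S,2R)-3-bromo-2-[(3R,4E)-1-carboxy-3,4-dimethylhex-4-en-1-yl]-1-methylcyclohex-3-ene-1-carboxylate (mixture at the carboxyl-bearing carbon) | BrC1=CCC[C@](C)(C(=O)OCC[Si](C)(C)C)[C@H]1C(C(=O)O)C[C@@H](C)/C(C)=C/C
F8 | step 11 | N-hydroxypyridine-2-thione ester of F7 | BrC1=CCC[C@](C)(C(=O)OCC[Si](C)(C)C)[C@H]1C(C(=O)On1ccccc1=S)C[C@@H](C)/C(C)=C/C
F9 | step 15 | 2-(trimethylsilyl)ethyl (1S,5S,6R,8aS)-5-(2-hydroxyethyl)-1,5,6-trimethyl-1,2,3,5,6,7,8,8a-octahydronaphthalene-1-carboxylate | OCC[C@]1(C)C2=CCC[C@](C)(C(=O)OCC[Si](C)(C)C)[C@H]2CC[C@H]1C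
F10 | step 15 | 2-(trimethylsilyl)ethyl (1S,5S,6R,8aS)-5-(2-iodoethyl)-1,5,6-trimethyl-1,2,3,5,6,7,8,8a-octahydronaphthalene-1-carboxylate | ICC[C@]1(C)C2=CCC[C@](C)(C(=O)OCC[Si](C)(C)C)[C@H]2CC[C@H]1C
F11 | step 15 | alkylzinc iodide from F10 | I[Zn]CC[C@]1(C)C2=CCC[C@](C)(C(=O)OCC[Si](C)(C)C)[C@H]2CC[C@H]1C
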